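Numbering: C6 (lactone O–CH), C5=C4 (C15 on C4), C3 (carbinol), C2, C1, C10 (tertiary carbinol, C14), C9 (angelate), C8, C7 (ring-fusion CH), C11/C12/C13 (lactone α-carbon, carbonyl, methylene).
Cuts: first the C9–O angelate ester, the C11=C13 methylene and the C3/C10 ethers; then the C4=C5 alkene and the C9 carbonyl are traced back to a C4–C9 σ bond; then the lactone C6–O and C7–C11 bonds; ring B is opened at C9–C10 (pinacol), C1=C2 (metathesis) and C3–C4 (allene addition).
Enabling feature: in the ten-membered ring C4 lies directly across from oxygenated C9, so a C4–C9 bond gives a cis-decalin (ring A: C4-C5-C6-C7-C8-C9; ring B: C4-C3-C2-C1-C10-C9) in which the C9–O bond, the shared C4–C9 bond and a C5 sulfonate form a 1,3-fragmentation array.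
Forward order: ring A is bought as 2-methylcyclohexane-1,3-dione; the C3–C2–C1–C10–C14 chain is attached at C4; ring B closes by C9–C10 pinacol coupling; the C11–C12 arm goes onto C7 and the γ-lactone ring closes at C6–O; fragmentation opens the decalin to the Z-cyclodecenone; the C9 ester and the C13 methylene come last.
Stereochemistry: a Trost ligand sets a sacrificial C3 centre that relays to C4, C9 and C10 in the pinacol step; the C9 hydroxyl directs hydride to C5; hydroboration anti to C5–O sets C6 and C7; C3 is re-set by hydride reduction of its ketone; the Z alkene follows from the stereospecific fragmentation; C9 comes from a Felkin–Anh reduction and the ester geometry from angelic acid.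

Key step: step 15

Remark: the ligand enantiomer is chosen to give the (R)-ether 4 in step 2.

Step 1
Reactants: 1 benzyl propargyl ether
Product: 2 benzyloxyallene
Conditions: KOtBu (0.2 equiv), THF, 0 to 25 °C
Reagents that add atoms: none
Why: Base-mediated propargyl–allenyl isomerisation should stop at the alkoxyallene, which is stabilised by conjugation of the ether oxygen with the cumulene; no stereocentre is formed.

Step 2
Reactants: 2 benzyloxyallene; 3 2-methylcyclohexane-1,3-dione
Product: 4 (R)-2-[1-(benzyloxy)prop-2-en-1-yl]-2-methylcyclohexane-1,3-dione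
Conditions: Pd2(dba)3·CHCl3 (2 mol%), DACH-phenyl Trost ligand (5 mol%) as the single enantiomer that gives 4, Et3N (10 mol%), CH2Cl2, 25 °C
Reagents that add atoms: none
Why: In this palladium-catalysed asymmetric addition of a 1,3-dicarbonyl pronucleophile to an alkoxyallene (Trost allylic alkylation manifold), hydropalladation gives an alkoxy-substituted π-allyl complex that the acidic dione attacks at the oxygen-bearing terminus, and the chiral diphosphine pocket sets C3 (R), used here only as a sacrificial control element.

Step 3
Reactants: 4 (R)-2-[1-(benzyloxy)prop-2-en-1-yl]-2-methylcyclohexane-1,3-dione; 5 but-3-en-2-one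
Product: 6 2-[(1R,2E)-1-(benzyloxy)-4-oxopent-2-en-1-yl]-2-methylcyclohexane-1,3-dione
Conditions: 5 (5 equiv), second-generation Hoveyda–Grubbs catalyst RuCl2(H2IMes)(=CH-C6H4-2-OiPr) (5 mol%), CH2Cl2, 40 °C
Reagents that add atoms: none
Why: Olefin cross-metathesis between a hindered terminal alkene that does not homodimerise and an excess of the electron-poor enone should give the E-enone and brings in C1, C10 and C14; C3 is untouched.

Step 4
Reactants: 6 2-[(1R,2E)-1-(benzyloxy)-4-oxopent-2-en-1-yl]-2-methylcyclohexane-1,3-dione
Product: 7 2-[(R)-1-(benzyloxy)-4-oxopentyl]-2-methylcyclohexane-1,3-dione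
Conditions: H2 (1 atm), RhCl(PPh3)3 (5 mol%), benzene, 25 °C
Reagents that add atoms: none
Why: Homogeneous hydrogenation with RhCl(PPh3)3 should saturate the disubstituted enone C=C without hydrogenolysis of the allylic benzyl ether or reduction of the ketones; no stereocentre changes.

Step 5
Reactants: 7 2-[(R)-1-(benzyloxy)-4-oxopentyl]-2-methylcyclohexane-1,3-dione
Product: 8 cis-decalin diol ketone (C5 ketone; C9–OH; C10–OH; C3–OBn)
Conditions: SmI2 (2.5 equiv), tBuOH (2 equiv), THF, −78 to 0 °C
Reagents that add atoms: none
Why: In this samarium diiodide pinacol cyclisation of a 1,6-diketone the C10 ketyl adds to one ring carbonyl through a chair-like transition state in which trivalent samarium bridges both oxygens (cis-diol, with C14 equatorial and away from the axial C15), the tether enforces the cis ring fusion (C9–OH cis to C15), and of the two diastereotopic ring carbonyls the one that leaves the C3 benzyloxy group equatorial on the forming ring B should be attacked, so the C3 centre fixes C4, C9 and C10.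

Step 6
Reactants: 8 cis-decalin diol ketone (C5 ketone; C9–OH; C10–OH; C3–OBn)
Product: 9 decalin enone (C5 ketone; C6=C7)
Conditions: IBX (2.5 equiv), 4-methoxypyridine N-oxide (2.5 equiv), DMSO, 25 °C
Reagents that add atoms: none
Why: IBX-mediated dehydrogenation of a ketone runs through the enol, which can form only towards C6 because C4 is quaternary, and tertiary alcohols and the benzyl ether are inert at room temperature.

Step 7
Reactants: 9 decalin enone (C5 ketone; C6=C7); 10 tert-butyl[(1-methoxyethenyl)oxy]dimethylsilane
Product: 12 decalin enone ester (CH2CO2Me on C7), via silyl enol ether 11 (not isolated)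
Conditions: 10 (3 equiv), MeCN, 55 °C; evaporate; Pd(OAc)2 (1.1 equiv), MeCN, 25 °C
Reagents that add atoms: none
Why: Mukaiyama–Michael addition of the ketene silyl acetal to C7 followed by Saegusa–Ito oxidation of the resulting silyl enol ether should re-form the enone with the C11–C12 arm on an sp2 C7, so the face of the addition does not matter.

Step 8
Reactants: 12 decalin enone ester (CH2CO2Me on C7)
Product: 13 decalin allylic alcohol (C5–OH trans to C9–OH)
Conditions: Me4NBH(OAc)3 (5 equiv), MeCN/AcOH 1:1, −30 °C
Reagents that add atoms: none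
Why: In this Evans–Saksena hydroxyl-directed reduction the axial C9 alkoxyborohydride should deliver hydride intramolecularly and in 1,2-fashion to the top face of the C5 carbonyl, giving the equatorial C5 alcohol anti to the C9 hydroxyl.

Step 9
Reactants: 13 decalin allylic alcohol (C5–OH trans to C9–OH)
Product: 15 hydroxy lactone (trans γ-lactone at C6–C7; C5–OH free), via tetrol ester 14 (not isolated)
Conditions: BH3·THF (5 equiv), THF, 0 °C; aq NaOAc, 30% H2O2, 25 °C; then PPTS (cat.), benzene, 50 °C
Reagents that add atoms: hydrogen peroxide (OO)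
Why: Hydroboration–oxidation of the trisubstituted C6=C7 alkene puts boron on the less substituted C6 and adds H and B syn from the face opposite the allylic C5 oxygen, which should set C6–OH trans to C5–OH and C7–H cis to C6–OH (arm trans to C6–O), and the trans-diequatorial hydroxy ester then lactonises under mild acid.

Step 10
Reactants: 15 hydroxy lactone (trans γ-lactone at C6–C7; C5–OH free)
Product: 16 C5 mesylate
Conditions: MsCl (1.5 equiv), Et3N (3 equiv), CH2Cl2, −20 to 0 °C
Reagents that add atoms: methanesulfonyl chloride (CS(=O)(=O)Cl)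
Why: Sulfonylation should be selective for the only secondary alcohol (C5) over the two hindered tertiary ones and leaves the C5 configuration unchanged.

Step 11
Reactants: 16 C5 mesylate
Product: 17 C3 alcohol (C3–OH cis to C15)
Conditions: H2 (1 atm), Pd(OH)2/C, EtOAc, 25 °C
Reagents that add atoms: none
Why: Hydrogenolysis should cleave the benzyl ether and leave mesylate, lactone and tertiary alcohols untouched; the molecule holds no alkene at this stage.

Step 12
Reactants: 17 C3 alcohol (C3–OH cis to C15)
Product: 18 C3 ketone
Conditions: SO3·pyridine (3 equiv), DMSO, iPr2NEt, CH2Cl2, 0 °C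
Reagents that add atoms: none
Why: Parikh–Doering oxidation should convert the secondary C3 alcohol to the ketone under conditions that do not cleave the vicinal tertiary diol or disturb the mesylate, erasing the sacrificial C3 centre.

Step 13
Reactants: 18 C3 ketone
Product: 19 C3 alcohol (C3–OH trans to C15)
Conditions: LiBH(sBu)3 (3.5 equiv), THF, −78 °C; then H2O
Reagents that add atoms: none
Why: The bulky hydride should attack equatorially, the axial path at C3 being blocked by the syn-axial C8 methylene of the lactone-locked cis-decalin, so the C3 hydroxyl ends up axial on ring B and trans to C15 as in the target.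

Step 14
Reactants: 19 C3 alcohol (C3–OH trans to C15)
Product: 20 fragmentation precursor (C3–OMOM; C5–OMs; C9–OH and C10–OH free)
Conditions: MOMCl (4 equiv), iPr2NEt (6 equiv), nBu4NI (cat.), CH2Cl2, 25 to 35 °C
Reagents that add atoms: chloromethyl methyl ether (COCCl)
Why: Alkylation with MOMCl under amine base should protect the only secondary hydroxyl, the tertiary C9 and C10 hydroxyls being too hindered to react under these conditions.

Step 15
Reactants: 20 fragmentation precursor (C3–OMOM; C5–OMs; C9–OH and C10–OH free)
Product: 21 Z-cyclodecenone lactone (C9 ketone; C10–OH; C3–OMOM)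
Conditions: KOtBu (2.2 equiv), THF, −20 to 0 °C; AcOH quench
Reagents that add atoms: none
Why: KOtBu deprotonates the C9 hydroxyl, and the alkoxide forms the C9 carbonyl while the C4–C9 σ bond shared by ring A and ring B becomes the C4=C5 π bond and mesylate leaves C5, all in one concerted antiperiplanar event. The closest known reaction type is the Grob (Wharton) fragmentation of decalin 1,3-diol monosulfonates to cyclodecenones. No ring is closed by bond formation: the ten-membered ring C1–C10 is released by cutting the bond common to the two six-membered rings, so no entropic cost of medium-ring closure is paid, and the γ-lactone is carried through unchanged. No new stereocentre is formed; the alkene geometry is fixed by the substrate, because the trans-fused lactone locks ring A in the chair that holds C5–OMs equatorial and antiperiplanar to C4–C9, and in the cis-fused decalin C3 is then axial on ring A and gauche to C6, which should give only the Z-C4=C5 alkene. The step needs fragmentation to win over substitution, elimination and C3–C4 scission: the mesylate has no antiperiplanar hydrogen, the C3 oxygen is capped as its MOM ether, and the C10 alkoxide has no leaving group in a 1,3-relation, so only the C9 alkoxide is productive.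

Step 16
Reactants: 21 Z-cyclodecenone lactone (C9 ketone; C10–OH; C3–OMOM)
Product: 22 bis-MOM cyclodecenone lactone
Conditions: MOMCl (6 equiv), iPr2NEt (10 equiv), NaI (cat.), DME, 50 °C
Reagents that add atoms: chloromethyl methyl ether (COCCl)
Why: O-Alkylation of the tertiary α-ketol hydroxyl with MOMCl masks C10–OH, now the only free hydroxyl, so that the next reduction is not chelation-controlled.

Step 17
Reactants: 22 bis-MOM cyclodecenone lactone
Product: 23 C9 alcohol (target configuration)
Conditions: NaBH4, MeOH, −40 °C
Reagents that add atoms: none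
Why: Borohydride reduction of the α-alkoxy ketone in a protic solvent should follow the polar Felkin–Anh model, hydride reaching C9 anti to the C10–O bond and past the small C14 methyl on the outer face of the ring, which gives the C9 configuration of the target; the lactone is not reduced at this temperature.

Step 18
Reactants: 23 C9 alcohol (target configuration); 24 N,N-dimethylmethyleneiminium iodide
Product: 27 α-methylene lactone alcohol, via Mannich base 25 (not isolated), via ammonium iodide 26 (not isolated)
Conditions: LiN(iPr)2 (2.3 equiv), THF, −78 °C; 24 (3 equiv), −78 to 0 °C; then MeI, MeOH, 25 °C; aq NaHCO3, CH2Cl2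
Reagents that add atoms: iodomethane (CI)
Why: In this α-methylenation by the Eschenmoser Mannich sequence the lithium lactone enolate is aminomethylated at C11, the amine is quaternised and mild base triggers β-elimination to the exocyclic alkene; C11 loses its stereocentre and C7 is not enolisable.

Step 19
Reactants: 27 α-methylene lactone alcohol; 28 angelic acid
Product: 29 bis-MOM ether of the target
Conditions: 28 (3 equiv), 2,4,6-Cl3C6H2COCl (3 equiv), Et3N (6 equiv), toluene, 25 °C; then 27, 75 °C
Reagents that add atoms: none
Why: Yamaguchi-type esterification through the mixed 2,4,6-trichlorobenzoic angelic anhydride, run without DMAP, should acylate the hindered secondary C9 alcohol while keeping the Z geometry of the angelate; no other hydroxyl is free.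

Step 20
Reactants: 29 bis-MOM ether of the target
Product: 30 CNP0549192.1
Conditions: Me2BBr (6 equiv), CH2Cl2, −78 °C; then THF/aq NaHCO3
Reagents that add atoms: none
Why: Me2BBr cleaves both MOM acetals at the acetal carbon at low temperature, so neither the allylic C3–O nor the tertiary C10–O bond is ionised and the angelate, α-methylene lactone and Z alkene should survive.

Compound list
1 | benzyl propargyl ether, [(prop-2-yn-1-yloxy)methyl]benzene | C#CCOCc1ccccc1 | starting material
2 | benzyloxyallene, [(propa-1,2-dien-1-yloxy)methyl]benzene | C=C=COCc1ccccc1 | intermediate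
3 | 2-methylcyclohexane-1,3-dione (ring A: C4 with C15 between the C5 and C9 carbonyls) | CC1C(=O)CCCC1=O | starting material
4 | (R)-2-[1-(benzyloxy)prop-2-en-1-yl]-2-methylcyclohexane-1,3-dione (C3 bears OBn) | C=C[C@@H](OCc1ccccc1)C1(C)C(=O)CCCC1=O | intermediate
5 | but-3-en-2-one | CC(=O)C=C | starting material
6 | 2-[(1R,2E)-1-(benzyloxy)-4-oxopent-2-en-1-yl]-2-methylcyclohexane-1,3-dione | CC(=O)/C=C/[C@@H](OCc1ccccc1)C1(C)C(=O)CCCC1=O | intermediate
7 | 2-[(R)-1-(benzyloxy)-4-oxopentyl]-2-methylcyclohexane-1,3-dione | CC(=O)CC[C@@H](OCc1ccccc1)C1(C)C(=O)CCCC1=O | intermediate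
8 | cis-decalin diol ketone, 8-(benzyloxy)-4a,5-dihydroxy-5,8a-dimethyloctahydronaphthalen-1(2H)-one: C5 ketone; C9–OH cis to C15; C10–OH cis to C9–OH; C3–OBn cis to C15 | C[C@]1(O)CC[C@@H](OCc3ccccc3)[C@]2(C)C(=O)CCC[C@]12O | intermediate
9 | decalin enone: as 8 with a C6=C7 double bond conjugated to the C5 ketone | C[C@]1(O)CC[C@@H](OCc3ccccc3)[C@]2(C)C(=O)C=CC[C@]12O | intermediate
10 | tert-butyl[(1-methoxyethenyl)oxy]dimethylsilane | C=C(OC)O[Si](C)(C)C(C)(C)C | starting material
11 | silyl enol ether (not isolated): C5–OTBS on a C5=C6 double bond; CH2CO2Me on C7, C7 configuration not controlled | C[C@]1(O)CC[C@@H](OCc3ccccc3)[C@]2(C)C(O[Si](C)(C)C(C)(C)C)=CC(CC(=O)OC)C[C@]12O | intermediate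
12 | decalin enone ester: C5 ketone; C6=C7 with CH2CO2Me on C7; C9–OH; C10–OH; C3–OBn | C[C@]1(O)CC[C@@H](OCc3ccccc3)[C@]2(C)C(=O)C=C(CC(=O)OC)C[C@]12O | intermediate
13 | decalin allylic alcohol: C5–OH trans to C9–OH and to C15; C6=C7 with CH2CO2Me on C7 | C[C@]1(O)CC[C@@H](OCc3ccccc3)[C@]2(C)[C@H](O)C=C(CC(=O)OC)C[C@]12O | intermediate
14 | tetrol ester (not isolated): C6–OH trans to C5–OH; C7–H cis to C6–OH | C[C@]1(O)CC[C@@H](OCc3ccccc3)[C@]2(C)[C@H](O)[C@@H](O)[C@H](CC(=O)OC)C[C@]12O | intermediate
15 | hydroxy lactone: trans-fused γ-lactone C6–O–C12(=O)–C11–C7; C5–OH; C9–OH; C10–OH; C3–OBn | O=C1C[C@@H]2C[C@]3(O)[C@@](C)(O)CC[C@@H](OCc4ccccc4)[C@]3(C)[C@H](O)[C@H]2O1 | intermediate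
16 | C5 mesylate of 15 | O=C1C[C@@H]2C[C@]3(O)[C@@](C)(O)CC[C@@H](OCc4ccccc4)[C@]3(C)[C@H](OS(C)(=O)=O)[C@H]2O1 | intermediate
17 | C3 alcohol, C3–OH cis to C15; C5–OMs | O=C1C[C@@H]2C[C@]3(O)[C@@](C)(O)CC[C@@H](O)[C@]3(C)[C@H](OS(C)(=O)=O)[C@H]2O1 | intermediate
18 | C3 ketone; C5–OMs | O=C1C[C@@H]2C[C@]3(O)[C@@](C)(O)CCC(=O)[C@]3(C)[C@H](OS(C)(=O)=O)[C@H]2O1 | intermediate
19 | C3 alcohol, C3–OH trans to C15 (axial on ring B); C5–OMs | O=C1C[C@@H]2C[C@]3(O)[C@@](C)(O)CC[C@H](O)[C@]3(C)[C@H](OS(C)(=O)=O)[C@H]2O1 | intermediate
20 | fragmentation precursor: cis-decalin lactone; C9–OH and C10–OH free; C3–OMOM; C5–OMs equatorial and trans to C6–O | O=C1C[C@@H]2C[C@]3(O)[C@@](C)(O)CC[C@H](OCOC)[C@]3(C)[C@H](OS(C)(=O)=O)[C@H]2O1 | intermediate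
21 | Z-cyclodecenone lactone: C9 ketone; C10–OH; C3–OMOM; (Z)-C4=C5 | O=C1C[C@@H]2CC(=O)[C@@](C)(O)CC[C@H](OCOC)/C(C)=C\[C@H]2O1 | intermediate
22 | bis-MOM cyclodecenone lactone: C9 ketone; C10–OMOM; C3–OMOM | O=C1C[C@@H]2CC(=O)[C@@](C)(OCOC)CC[C@H](OCOC)/C(C)=C\[C@H]2O1 | intermediate
23 | C9 alcohol with the C9 configuration of the target | O=C1C[C@@H]2C[C@H](O)[C@@](C)(OCOC)CC[C@H](OCOC)/C(C)=C\[C@H]2O1 | intermediate
24 | N,N-dimethylmethyleneiminium iodide (Eschenmoser's salt) | C=[N+](C)C.[I-] | starting material
25 | Mannich base (not isolated): CH2NMe2 on C11 | CN(C)CC1C(=O)O[C@@H]2/C=C(/C)[C@@H](OCOC)CC[C@](C)(OCOC)[C@@H](O)C[C@@H]12 | intermediate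
26 | ammonium iodide (not isolated): CH2NMe3 iodide on C11 | C[N+](C)(C)CC1C(=O)O[C@@H]2/C=C(/C)[C@@H](OCOC)CC[C@](C)(OCOC)[C@@H](O)C[C@@H]12.[I-] | intermediate
27 | α-methylene lactone alcohol: C11=C13; C9–OH free | C=C1C(=O)O[C@@H]2/C=C(/C)[C@@H](OCOC)CC[C@](C)(OCOC)[C@@H](O)C[C@@H]12 | intermediate
28 | angelic acid, (Z)-2-methylbut-2-enoic acid | C/C=C(/C)C(=O)O | starting material
29 | bis-MOM ether of the target (C9 angelate) | C=C1C(=O)O[C@@H]2/C=C(/C)[C@@H](OCOC)CC[C@](C)(OCOC)[C@@H](OC(=O)/C(C)=C\C)C[C@@H]12 | intermediate
30 | CNP0549192.1 | C=C1C(=O)O[C@@H]2/C=C(/C)[C@@H](O)CC[C@](C)(O)[C@@H](OC(=O)/C(C)=C\C)C[C@@H]12 | target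

Total step count: 20. Longest linear sequence: 20 steps (1 to 30); 3, 5, 10, 24 and 28 are bought.

Steps most likely to fail

Step 5. The coupling may discriminate poorly between the two diastereotopic ring carbonyls, or the 1,3-dione unit may be reduced on its own (cyclopropanediol formation, retro-aldol cleavage) before the ketyl finds its partner. The fallback sets out from 4 and comes back at 8, and differentiates the ring carbonyls before the coupling. Noyori asymmetric transfer hydrogenation (RuCl(p-cymene)[(R,R)-TsDPEN] or its mirror image, HCO2H/Et3N) should reduce the carbonyl destined to be C5 from the methyl face and give hydroxy ketone F1. Cross-metathesis with 5 as in step 3 should give enone F2, and hydrogenation as in step 4 keto alcohol F3. SmI2 then has a single ring ketone to couple with and should give triol F4. Parikh–Doering oxidation of its only secondary hydroxyl returns 8.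

Step 9. Borane may add to the wrong face of the C6=C7 alkene, or reduce the ester, so that C6 and C7 are set with poor control. The fallback sets out from 12 and comes back at 15, and sets C7 and C6 in separate steps. Conjugate reduction with [(Ph3P)CuH]6 should deliver hydride to the top face of C7 and give keto ester F5. Soft enolisation (TMSOTf, Et3N) should give the persilylated enol ether F6. Rubottom oxidation (mCPBA, then citric acid) should place the C6 hydroxyl anti to the C7 arm in hydroxy ketone F7. PPTS should close keto lactone F8, and the directed reduction of step 8 returns 15.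

Step 17. The conformation of the ten-membered ring, not the Felkin–Anh preference, may decide which face of the C9 carbonyl is open, so that hydride adds from the other side. The fallback sets out from 22 and comes back at 23, and corrects the centre by inversion. If the C9-epimeric alcohol F9 is the main product, Mitsunobu esterification (4-nitrobenzoic acid, PPh3, DIAD, toluene) should invert C9 and give 4-nitrobenzoate F10. Mild methanolysis (K2CO3, MeOH, 0 °C) should then return 23.

Further compounds
F1 | step 5 | hydroxy ketone: 2-[(R)-1-(benzyloxy)allyl]-3-hydroxy-2-methylcyclohexanone, hydroxyl cis to the side chain | C=C[C@@H](OCc1ccccc1)[C@]2(C)[C@H](O)CCCC2=O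
F2 | step 5 | enone: F1 with the side chain extended to (E)-CH=CH–C(=O)CH3 | CC(=O)/C=C/[C@@H](OCc1ccccc1)[C@]2(C)[C@H](O)CCCC2=O
F3 | step 5 | keto alcohol: F2 with the side-chain alkene saturated | CC(=O)CC[C@@H](OCc1ccccc1)[C@]2(C)[C@H](O)CCCC2=O
F4 | step 5 | triol: cis-decalin with C5–OH, C9–OH, C10–OH and C3–OBn | C[C@]1(O)CC[C@@H](OCc3ccccc3)[C@]2(C)[C@H](O)CCC[C@]12O
F5 | step 9 | keto ester: 12 with C6–C7 saturated, arm on C7 trans to C15 | C[C@]1(O)CC[C@@H](OCc3ccccc3)[C@]2(C)C(=O)C[C@H](CC(=O)OC)C[C@]12O
F6 | step 9 | persilylated enol ether: C5–OTMS on C5=C6; C9–OTMS; C10–OTMS | C[C@]1(O[Si](C)(C)C)CC[C@@H](OCc3ccccc3)[C@]2(C)C(O[Si](C)(C)C)=C[C@H](CC(=O)OC)C[C@]12O[Si](C)(C)C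
F7 | step 9 | hydroxy ketone: C5 ketone; C6–OH trans to the C7 arm | C[C@]1(O)CC[C@@H](OCc3ccccc3)[C@]2(C)C(=O)[C@@H](O)[C@H](CC(=O)OC)C[C@]12O
F8 | step 9 | keto lactone: trans γ-lactone at C6–C7; C5 ketone | O=C1C[C@@H]2C[C@]3(O)[C@@](C)(O)CC[C@@H](OCc4ccccc4)[C@]3(C)C(=O)[C@H]2O1
F9 | step 17 | C9-epimeric alcohol of 23 | O=C1C[C@@H]2C[C@@H](O)[C@@](C)(OCOC)CC[C@H](OCOC)/C(C)=C\[C@H]2O1
F10 | step 17 | 4-nitrobenzoate of 23 at C9–O | O=C1C[C@@H]2C[C@H](OC(=O)c3ccc(cc3)[N+](=O)[O-])[C@@](C)(OCOC)CC[C@H](OCOC)/C(C)=C\[C@H]2O1
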